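**Retrosynthetic overview**
1. Target ⇐ 6α-alcohol (acetylation) ⇐ ring A β-keto ester carrying the C11–O–coumarin ether (enol-ether cleavage, decarbomethoxylation, desilylation) ⇐ C11 alcohol + umbelliferone (Mitsunobu).
2. C11 alcohol ⇐ drima-7,9(11)-diene (hydroboration from the α face) ⇐ C9 ketone (C8 methylation, dehydrogenation, methylenation), with the C3 β-keto ester masked as its methoxymethyl enol ether.
3. Decalin ⇐ one-flask Michael–Michael–Dieckmann union of methyl isobutyrate enolate, (S)-4-silyloxy-2-methylcyclohex-2-enone and methyl acrylate (C4–C5, C1–C10, C2–C3); ring B is present from the start and ring A is closed in this step.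
4. Structural basis: ring A is joined to ring B only through C4–C5 and C1–C10, which are trans to each other, and C4–C5 is also trans to the C6 oxygen; a cyclohexenone with C9 as carbonyl, C10=C5 as alkene and the C6 oxygen in place can therefore relay C6 → C5 → C10.
5. Enone ⇐ CBS reduction, silylation and deketalisation of 6-methyl-1,4-dioxaspiro[4.5]dec-6-en-8-one ⇐ 1,4-dioxaspiro[4.5]dec-6-en-8-one (conjugate methylation, Saegusa–Ito oxidation).

Key step: step 6

Remark: decalins are described with drimane numbering and α/β descriptors (C10 methyl β; ring A = C1–C5/C10, ring B = C5–C10), and 1 is taken as a purchased compound.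

**Route**

Step 1
Reactants: 1 1,4-dioxaspiro[4.5]dec-6-en-8-one
Product: 2 trimethyl[(6-methyl-1,4-dioxaspiro[4.5]dec-7-en-8-yl)oxy]silane (racemic)
Conditions: MeMgBr, CuBr·SMe2 (5 mol %), Me3SiCl, HMPA, THF, −78 °C; Et3N, pentane work-up
Reagents that add atoms: methylmagnesium bromide C[Mg]Br; chlorotrimethylsilane C[Si](C)(C)Cl
Why: copper-catalysed conjugate addition of the Grignard reagent, accelerated by the silyl chloride, should trap the regiodefined enolate as its silyl enol ether; the stereocentre formed here is removed again in step 2.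

Step 2
Reactants: 2 trimethyl[(6-methyl-1,4-dioxaspiro[4.5]dec-7-en-8-yl)oxy]silane
Product: 3 6-methyl-1,4-dioxaspiro[4.5]dec-6-en-8-one
Conditions: Pd(OAc)2 (10 mol %), O2 (1 atm), DMSO, 40 °C
Reagents that add atoms: none
Why: Saegusa–Ito oxidation, in which the palladium enolate has a β-hydrogen only at the methyl-bearing carbon, so the enone should re-form with the methyl group on its β-carbon.

Step 3
Reactants: 3 6-methyl-1,4-dioxaspiro[4.5]dec-6-en-8-one
Product: 4 (S)-6-methyl-1,4-dioxaspiro[4.5]dec-6-en-8-ol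
Conditions: (R)-Me-CBS oxazaborolidine [(R)-1-methyl-3,3-diphenyltetrahydro-1H,3H-pyrrolo[1,2-c][1,3,2]oxazaborole] (0.2 equiv), catecholborane, toluene, −78 °C; MeOH, aq NaOH work-up
Reagents that add atoms: none
Why: Corey–Bakshi–Shibata 1,2-reduction in which the alkenyl flank of the ketone acts as the large group, so the (R)-catalyst should deliver hydride to give the (S)-carbinol (the future C6).

Step 4
Reactants: 4 (S)-6-methyl-1,4-dioxaspiro[4.5]dec-6-en-8-ol
Product: 5 (8S)-8-(tert-butyldimethylsilyloxy)-6-methyl-1,4-dioxaspiro[4.5]dec-6-ene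
Conditions: t-BuMe2SiCl, imidazole, DMF, rt
Reagents that add atoms: tert-butyldimethylsilyl chloride CC(C)(C)[Si](C)(C)Cl
Why: standard silylation of a secondary allylic alcohol under basic conditions that leave the vinylogous ketal untouched.

Step 5
Reactants: 5 (8S)-8-(tert-butyldimethylsilyloxy)-6-methyl-1,4-dioxaspiro[4.5]dec-6-ene
Product: 6 (S)-4-(tert-butyldimethylsilyloxy)-2-methylcyclohex-2-en-1-one
Conditions: pyridinium p-toluenesulfonate (0.2 equiv), acetone/H2O 9:1, 40 °C
Reagents that add atoms: water O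
Why: mild acid hydrolysis of an α,β-unsaturated dioxolane, which ionises far more readily than the secondary silyl ether, should release the conjugated enone without touching C6.

Step 6
Reactants: 6 (S)-4-(tert-butyldimethylsilyloxy)-2-methylcyclohex-2-en-1-one; 7 methyl isobutyrate; 8 methyl acrylate
Product: 12 methyl 6α-(tert-butyldimethylsilyloxy)-3-hydroxy-9-oxo-11,12-dinor-5α-drim-2-ene-2-carboxylate (enol form of the C3 β-keto ester), via lithium enolate of methyl isobutyrate 9 (not isolated), via lithium C9 enolate of the C5 Michael adduct 10 (not isolated), via lithium ester enolate of the keto diester 11 (not isolated)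
Conditions: LiN(i-Pr)2 (1.1 equiv), 7, THF, −78 °C; 6, −78 → 0 °C; 8 (1.05 equiv), −78 → 0 °C; MeOH, 0 → 40 °C; AcOH
Reagents that add atoms: none
Why: The ester enolate adds to C5 of the enone (any 1,2-adduct should revert on warming), the resulting C9/C10 enolate adds through C10 to methyl acrylate, and the propanoate enolate, kept available by the lithium methoxide/methanol equilibration, attacks the isobutyrate ester carbonyl, so C4–C5, C1–C10 and C2–C3 form in one flask. The closest known reaction type is the Michael–Michael–ring-closure annulation of an ester enolate, a cyclohexenone and an acrylate that ends in a Dieckmann condensation. Ring A closes 6-exo-trig at the C3 ester carbonyl, and loss of methoxide followed by deprotonation at C2 makes the β-keto ester enolate the thermodynamic sink, whereas the bridged diketones that the C8 enolate could form cannot be stabilised at a bridgehead and should revert. C5 is set by attack anti to the C6 silyloxy group, and C10 by axial attack of the acrylate anti to the bulky C5 substituent, which together should give the trans ring fusion with 5α-H and 10β-methyl. The step needs a regiodefined C9/C10 enolate, secured by generating it through conjugate addition and trapping it cold, and a single mode of ring closure, secured because C4 is quaternary and only C2 can end up as a stabilised enolate.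

Step 7
Reactants: 12 methyl 6α-(tert-butyldimethylsilyloxy)-3-hydroxy-9-oxo-11,12-dinor-5α-drim-2-ene-2-carboxylate
Product: 14 methyl 6α-(tert-butyldimethylsilyloxy)-3-(methoxymethoxy)-9-oxo-11,12-dinor-5α-drim-2-ene-2-carboxylate, via sodium enolate of the β-keto ester 13 (not isolated)
Conditions: NaH (1.05 equiv), THF, 0 °C; MeOCH2Cl, 0 °C → rt
Reagents that add atoms: chloromethyl methyl ether COCCl
Why: O-alkylation of a β-keto ester enolate by a hard alkoxymethyl chloride should mask C3 as an enol ether and remove the acidic C2 hydrogen, leaving C9 as the only reactive carbonyl.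

Step 8
Reactants: 14 methyl 6α-(tert-butyldimethylsilyloxy)-3-(methoxymethoxy)-9-oxo-11,12-dinor-5α-drim-2-ene-2-carboxylate
Product: 16 methyl 6α-(tert-butyldimethylsilyloxy)-3-(methoxymethoxy)-9-oxo-11-nor-5α-drim-2-ene-2-carboxylate (C8 epimers), via C8 lithium enolate of the enol ether 15 (not isolated)
Conditions: LiN(i-Pr)2 (1.1 equiv), THF, −78 °C; MeI, −78 → −20 °C
Reagents that add atoms: iodomethane CI
Why: enolate alkylation at C8, the only enolisable position of the C9 ketone since C10 is quaternary; the C8 configuration is irrelevant because C8 becomes trigonal in step 9.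

Step 9
Reactants: 16 methyl 6α-(tert-butyldimethylsilyloxy)-3-(methoxymethoxy)-9-oxo-11-nor-5α-drim-2-ene-2-carboxylate
Product: 18 methyl 6α-(tert-butyldimethylsilyloxy)-3-(methoxymethoxy)-9-(trimethylsilyloxy)-11-nor-5α-drima-2,8-diene-2-carboxylate, via lithium enolate of the 8-methyl ketone 17 (not isolated)
Conditions: LiN(i-Pr)2, THF, −78 → 0 °C; Me3SiCl, Et3N, −78 °C → rt
Reagents that add atoms: chlorotrimethylsilane C[Si](C)(C)Cl
Why: O-silylation of the single possible (C8=C9) enolate under non-Lewis-acidic conditions that spare the methoxymethyl enol ether.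

Step 10
Reactants: 18 methyl 6α-(tert-butyldimethylsilyloxy)-3-(methoxymethoxy)-9-(trimethylsilyloxy)-11-nor-5α-drima-2,8-diene-2-carboxylate
Product: 19 methyl 6α-(tert-butyldimethylsilyloxy)-3-(methoxymethoxy)-9-oxo-11-nor-5α-drima-2,7-diene-2-carboxylate
Conditions: Pd(OAc)2 (1.1 equiv), MeCN, 40 °C
Reagents that add atoms: none
Why: Saegusa–Ito oxidation, in which β-hydride elimination toward the ring CH2 (C7) should give the conjugated endocyclic 8-methyl-7-en-9-one, as is usual for 2-methylcyclohexanone enol silanes.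

Step 11
Reactants: 19 methyl 6α-(tert-butyldimethylsilyloxy)-3-(methoxymethoxy)-9-oxo-11-nor-5α-drima-2,7-diene-2-carboxylate
Product: 20 methyl 6α-(tert-butyldimethylsilyloxy)-3-(methoxymethoxy)-5α-drima-2,7,9(11)-triene-2-carboxylate
Conditions: Cp2Ti(μ-Cl)(μ-CH2)AlMe2, pyridine, THF/toluene, −40 °C → rt
Reagents that add atoms: Tebbe reagent C[Al-]1(C)C[Ti](C2C=CC=C2)(C2C=CC=C2)[Cl+]1
Why: Tebbe methylenation is non-basic, so the C6 stereocentre γ to the enone is not at risk, and the titanium carbene should react with the hindered ketone in preference to the deactivated vinylogous carbonate ester.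

Step 12
Reactants: 20 methyl 6α-(tert-butyldimethylsilyloxy)-3-(methoxymethoxy)-5α-drima-2,7,9(11)-triene-2-carboxylate
Product: 22 methyl 6α-(tert-butyldimethylsilyloxy)-11-hydroxy-3-(methoxymethoxy)-5α,9α-drima-2,7-diene-2-carboxylate, via 11-boryl adduct 21 (not isolated)
Conditions: 9-borabicyclo[3.3.1]nonane, THF, rt → 50 °C; then H2O2, aq NaOH, 0 °C
Reagents that add atoms: hydrogen peroxide OO
Why: anti-Markovnikov hydroboration–oxidation at the exocyclic terminus of the diene, with hydrogen delivered to C9 from the α face opposite the axial C10 methyl group, should set 9α-H (C11 β) and leave the trisubstituted C7=C8 and the push–pull C2=C3 alkenes untouched.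

Step 13
Reactants: 22 methyl 6α-(tert-butyldimethylsilyloxy)-11-hydroxy-3-(methoxymethoxy)-5α,9α-drima-2,7-diene-2-carboxylate; 23 umbelliferone (7-hydroxy-2H-chromen-2-one)
Product: 24 methyl 6α-(tert-butyldimethylsilyloxy)-3-(methoxymethoxy)-11-[(2-oxo-2H-chromen-7-yl)oxy]-5α,9α-drima-2,7-diene-2-carboxylate
Conditions: PPh3, i-PrO2CN=NCO2i-Pr, THF, 0 °C → rt
Reagents that add atoms: none
Why: Mitsunobu etherification of a primary alcohol with an acidic phenol, which needs no base and so spares the coumarin lactone; no stereocentre is involved.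

Step 14
Reactants: 24 methyl 6α-(tert-butyldimethylsilyloxy)-3-(methoxymethoxy)-11-[(2-oxo-2H-chromen-7-yl)oxy]-5α,9α-drima-2,7-diene-2-carboxylate
Product: 25 methyl 6α-(tert-butyldimethylsilyloxy)-3-hydroxy-11-[(2-oxo-2H-chromen-7-yl)oxy]-5α,9α-drima-2,7-diene-2-carboxylate (enol form of the C3 β-keto ester)
Conditions: pyridinium p-toluenesulfonate, MeOH, 50 °C
Reagents that add atoms: none
Why: acid-catalysed acetal exchange to methanol, in which the enol of a β-keto ester is a good leaving group, should cleave the methoxymethyl enol ether under acidity too weak to ionise the allylic silyl ether.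

Step 15
Reactants: 25 methyl 6α-(tert-butyldimethylsilyloxy)-3-hydroxy-11-[(2-oxo-2H-chromen-7-yl)oxy]-5α,9α-drima-2,7-diene-2-carboxylate
Product: 26 7-{[6α-(tert-butyldimethylsilyloxy)-3-oxo-5α,9α-drim-7-en-11-yl]oxy}-2H-chromen-2-one
Conditions: LiCl, H2O, DMSO, 140 °C
Reagents that add atoms: none
Why: Krapcho decarbomethoxylation of a β-keto methyl ester under essentially neutral conditions, which the aryl ether, coumarin and silyl ether should tolerate.

Step 16
Reactants: 26 7-{[6α-(tert-butyldimethylsilyloxy)-3-oxo-5α,9α-drim-7-en-11-yl]oxy}-2H-chromen-2-one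
Product: 27 7-[(6α-hydroxy-3-oxo-5α,9α-drim-7-en-11-yl)oxy]-2H-chromen-2-one
Conditions: Bu4NF, AcOH, THF, rt → 45 °C
Reagents that add atoms: none
Why: fluoride desilylation buffered with acetic acid avoids both the acid that could ionise the allylic alcohol and the free alkoxide that could open the lactone.

Step 17
Reactants: 27 7-[(6α-hydroxy-3-oxo-5α,9α-drim-7-en-11-yl)oxy]-2H-chromen-2-one
Product: 28 7-[(6α-acetoxy-3-oxo-5α,9α-drim-7-en-11-yl)oxy]-2H-chromen-2-one (CNP0140705.1)
Conditions: Ac2O, pyridine, 4-(dimethylamino)pyridine (cat.), CH2Cl2, rt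
Reagents that add atoms: acetic anhydride CC(=O)OC(C)=O
Why: nucleophile-catalysed acylation of the only hydroxyl group, with retention at C6.

**Compound list**
1 | 1,4-dioxaspiro[4.5]dec-6-en-8-one | O=C1C=CC2(CC1)OCCO2 | starting material
2 | trimethyl[(6-methyl-1,4-dioxaspiro[4.5]dec-7-en-8-yl)oxy]silane (racemic) | C[Si](C)(C)OC1=CC(C)C2(CC1)OCCO2 | intermediate
3 | 6-methyl-1,4-dioxaspiro[4.5]dec-6-en-8-one | CC1=CC(=O)CCC12OCCO2 | intermediate
4 | (S)-6-methyl-1,4-dioxaspiro[4.5]dec-6-en-8-ol | O[C@H]1CCC2(OCCO2)C(C)=C1 | intermediate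
5 | (8S)-8-(tert-butyldimethylsilyloxy)-6-methyl-1,4-dioxaspiro[4.5]dec-6-ene | CC(C)(C)[Si](C)(C)O[C@H]1CCC2(OCCO2)C(C)=C1 | intermediate
6 | (S)-4-(tert-butyldimethylsilyloxy)-2-methylcyclohex-2-en-1-one | CC(C)(C)[Si](C)(C)O[C@H]1CCC(=O)C(C)=C1 | intermediate
7 | methyl isobutyrate | COC(=O)C(C)C | starting material
8 | methyl acrylate | C=CC(=O)OC | starting material
9 | lithium enolate of methyl isobutyrate | [Li]OC(OC)=C(C)C | intermediate
10 | first Michael adduct as lithium enolate: ring B with C9–OLi, C9=C10, C10 methyl, and C5 bearing C(CH3)2CO2Me trans to the C6 silyloxy group | CC(C)(C)[Si](C)(C)O[C@H]1CCC(O[Li])=C(C)[C@@H]1C(C)(C)C(=O)OC | intermediate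
11 | second Michael adduct as lithium ester enolate: C9 ketone, C10 bearing methyl and the CH2CH=C(OLi)OMe chain trans to the C5 C(CH3)2CO2Me group | CC(C)(C)[Si](C)(C)O[C@H]1CCC(=O)[C@@](C)(CC=C(O[Li])OC)[C@@H]1C(C)(C)C(=O)OC | intermediate
12 | methyl 6α-(tert-butyldimethylsilyloxy)-3-hydroxy-9-oxo-11,12-dinor-5α-drim-2-ene-2-carboxylate (trans-fused, 10β-methyl; enol form of the C3 β-keto ester) | CC(C)(C)[Si](C)(C)O[C@H]1CCC(=O)[C@@]2(C)CC(C(=O)OC)=C(O)C(C)(C)[C@H]12 | intermediate
13 | sodium enolate of 12 | CC(C)(C)[Si](C)(C)O[C@H]1CCC(=O)[C@@]2(C)CC(C(=O)OC)=C(O[Na])C(C)(C)[C@H]12 | intermediate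
14 | methyl 6α-(tert-butyldimethylsilyloxy)-3-(methoxymethoxy)-9-oxo-11,12-dinor-5α-drim-2-ene-2-carboxylate | CC(C)(C)[Si](C)(C)O[C@H]1CCC(=O)[C@@]2(C)CC(C(=O)OC)=C(OCOC)C(C)(C)[C@H]12 | intermediate
15 | C8=C9 lithium enolate of 14 | CC(C)(C)[Si](C)(C)O[C@H]1CC=C(O[Li])[C@@]2(C)CC(C(=O)OC)=C(OCOC)C(C)(C)[C@H]12 | intermediate
16 | methyl 6α-(tert-butyldimethylsilyloxy)-3-(methoxymethoxy)-9-oxo-11-nor-5α-drim-2-ene-2-carboxylate (8-methyl, C8 epimers) | CC(C)(C)[Si](C)(C)O[C@H]1CC(C)C(=O)[C@@]2(C)CC(C(=O)OC)=C(OCOC)C(C)(C)[C@H]12 | intermediate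
17 | C8=C9 lithium enolate of 16 | CC(C)(C)[Si](C)(C)O[C@H]1CC(C)=C(O[Li])[C@@]2(C)CC(C(=O)OC)=C(OCOC)C(C)(C)[C@H]12 | intermediate
18 | methyl 6α-(tert-butyldimethylsilyloxy)-3-(methoxymethoxy)-9-(trimethylsilyloxy)-11-nor-5α-drima-2,8-diene-2-carboxylate | CC(C)(C)[Si](C)(C)O[C@H]1CC(C)=C(O[Si](C)(C)C)[C@@]2(C)CC(C(=O)OC)=C(OCOC)C(C)(C)[C@H]12 | intermediate
19 | methyl 6α-(tert-butyldimethylsilyloxy)-3-(methoxymethoxy)-9-oxo-11-nor-5α-drima-2,7-diene-2-carboxylate | CC(C)(C)[Si](C)(C)O[C@H]1C=C(C)C(=O)[C@@]2(C)CC(C(=O)OC)=C(OCOC)C(C)(C)[C@H]12 | intermediate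
20 | methyl 6α-(tert-butyldimethylsilyloxy)-3-(methoxymethoxy)-5α-drima-2,7,9(11)-triene-2-carboxylate | CC(C)(C)[Si](C)(C)O[C@H]1C=C(C)C(=C)[C@@]2(C)CC(C(=O)OC)=C(OCOC)C(C)(C)[C@H]12 | intermediate
21 | 11-(9-borabicyclo[3.3.1]nonan-9-yl) adduct of 20 (9α-H) | CC(C)(C)[Si](C)(C)O[C@H]1C=C(C)[C@H](CB3C4CCCC3CCC4)[C@@]2(C)CC(C(=O)OC)=C(OCOC)C(C)(C)[C@H]12 | intermediate
22 | methyl 6α-(tert-butyldimethylsilyloxy)-11-hydroxy-3-(methoxymethoxy)-5α,9α-drima-2,7-diene-2-carboxylate | CC(C)(C)[Si](C)(C)O[C@H]1C=C(C)[C@H](CO)[C@@]2(C)CC(C(=O)OC)=C(OCOC)C(C)(C)[C@H]12 | intermediate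
23 | umbelliferone (7-hydroxy-2H-chromen-2-one) | O=c1ccc2ccc(O)cc2o1 | starting material
24 | methyl 6α-(tert-butyldimethylsilyloxy)-3-(methoxymethoxy)-11-[(2-oxo-2H-chromen-7-yl)oxy]-5α,9α-drima-2,7-diene-2-carboxylate | CC(C)(C)[Si](C)(C)O[C@H]1C=C(C)[C@H](COc3ccc4ccc(=O)oc4c3)[C@@]2(C)CC(C(=O)OC)=C(OCOC)C(C)(C)[C@H]12 | intermediate
25 | methyl 6α-(tert-butyldimethylsilyloxy)-3-hydroxy-11-[(2-oxo-2H-chromen-7-yl)oxy]-5α,9α-drima-2,7-diene-2-carboxylate (enol form of the C3 β-keto ester) | CC(C)(C)[Si](C)(C)O[C@H]1C=C(C)[C@H](COc3ccc4ccc(=O)oc4c3)[C@@]2(C)CC(C(=O)OC)=C(O)C(C)(C)[C@H]12 | intermediate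
26 | 7-{[6α-(tert-butyldimethylsilyloxy)-3-oxo-5α,9α-drim-7-en-11-yl]oxy}-2H-chromen-2-one | CC(C)(C)[Si](C)(C)O[C@H]1C=C(C)[C@H](COc3ccc4ccc(=O)oc4c3)[C@@]2(C)CCC(=O)C(C)(C)[C@H]12 | intermediate
27 | 7-[(6α-hydroxy-3-oxo-5α,9α-drim-7-en-11-yl)oxy]-2H-chromen-2-one | O[C@H]1C=C(C)[C@H](COc3ccc4ccc(=O)oc4c3)[C@@]2(C)CCC(=O)C(C)(C)[C@H]12 | intermediate
28 | 7-[(6α-acetoxy-3-oxo-5α,9α-drim-7-en-11-yl)oxy]-2H-chromen-2-one (CNP0140705.1) | CC(=O)O[C@H]1C=C(C)[C@H](COc2ccc3ccc(=O)oc3c2)[C@@]2(C)CCC(=O)C(C)(C)[C@H]12 | target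

**Step count and risks**

Total: 17 steps. Longest linear sequence: 17 steps (from 1; compounds 7, 8 and 23 are purchased and enter at steps 6 and 13).

Steps most likely to fail:

1. Step 6. The one-flask annulation may suffer from 1,2-addition that does not revert, from proton transfer that scrambles the C9/C10 enolate, or from acrylate oligomerisation that outruns ring closure. Fallback: the three bonds are made in separate operations, setting out from 6 and returning at 12. Mukaiyama–Michael addition of the purchased silyl ketene acetal of methyl isobutyrate, Me2C=C(OMe)OSiMe3, to 6 (Me3SiOTf cat., CH2Cl2, −78 °C) should give the C9 trimethylsilyl enol ether of the C5 adduct F1. MeLi (THF, 0 °C) then releases the regiodefined lithium enolate, which is added to methyl acrylate 8 at −78 °C and quenched to the keto diester F2. NaOMe in MeOH closes ring A by Dieckmann condensation to 12.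

2. Step 12. Hydroboration of the conjugated diene may lose regiocontrol (attack at the ring alkene) or facial control at C9. Fallback: C11 is brought in as a carbonyl adduct and C9–H is set by a stereospecific hydrogenolysis, setting out from enone 19 and returning at 22. Corey–Chaykovsky epoxidation (Me3S+ I−, KN(SiMe3)2, THF, −10 °C), with the ylide approaching C9 anti to the C10 methyl, should give the 9β,11-epoxide F4. Formate hydrogenolysis of this vinyl epoxide with zerovalent palladium (Pd2(dba)3·CHCl3 cat., n-Bu3P, HCO2H, Et3N, dioxane, rt) delivers hydride to C9 with inversion, giving the 9α-H homoallylic alcohol 22.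

3. Step 11. Methylenation may stall at the carbonyl flanked by the quaternary C10 and the substituted C8, or the reagent may begin to attack the ester on warming. Fallback: the carbon is added as a nucleophile and the alkene formed by dehydration, setting out from 19 and returning at 20. MeLi/CeCl3 (THF, −78 °C) should add to the ketone from the α face to give the tertiary allylic alcohol F3. Dehydration with MeO2CN(−)SO2N(+)Et3 (Burgess reagent, toluene, 50 °C) can only place the new alkene at C9=C11, since C10 is quaternary and C8 carries no hydrogen, and so should give diene 20.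

**Further compounds**
F1 | step 6 | C9 trimethylsilyl enol ether of the C5 Michael adduct (C5 substituent trans to the C6 silyloxy group) | CC(C)(C)[Si](C)(C)O[C@H]1CCC(O[Si](C)(C)C)=C(C)[C@@H]1C(C)(C)C(=O)OC
F2 | step 6 | keto diester: ring B C9 ketone with C10 bearing methyl and CH2CH2CO2Me trans to the C5 C(CH3)2CO2Me group | CC(C)(C)[Si](C)(C)O[C@H]1CCC(=O)[C@@](C)(CCC(=O)OC)[C@@H]1C(C)(C)C(=O)OC
F3 | step 11 | methyl 6α-(tert-butyldimethylsilyloxy)-9β-hydroxy-3-(methoxymethoxy)-5α-drima-2,7-diene-2-carboxylate (9α-methyl tertiary alcohol) | CC(C)(C)[Si](C)(C)O[C@H]1C=C(C)[C@](C)(O)[C@@]2(C)CC(C(=O)OC)=C(OCOC)C(C)(C)[C@H]12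
F4 | step 12 | methyl 6α-(tert-butyldimethylsilyloxy)-9β,11-epoxy-3-(methoxymethoxy)-5α-drima-2,7-diene-2-carboxylate | CC(C)(C)[Si](C)(C)O[C@H]1C=C(C)[C@@]3(CO3)[C@@]2(C)CC(C(=O)OC)=C(OCOC)C(C)(C)[C@H]12
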